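**Remark on the chemistry.** The tertiary propargyl unit is brought in as commercial 3-chloro-3-methylbut-1-yne. The transient dienone 11 forms as a racemate at C6 and loses that centre on enolisation.

## Analysis of the target

6-Prenylisocaviunin (12) is an isoflavone: a 4H-chromen-4-one (benzo ring A fused to pyranone ring C) with a 2,4,5-trimethoxyphenyl ring B at C3 and hydrogen at C2. Ring A is fully substituted: a hydroxyl at C5 chelated to the C4 carbonyl, a 3-methylbut-2-enyl (prenyl) group at C6, a free hydroxyl at C7 and a methoxy group at C8, next to the ring oxygen at C8a. There is no stereocentre and no stereogenic double bond, so the whole problem is positional. The sensitive points are the prenyl alkene between two phenols (acid closes it to a dimethylchroman), the pyranone (bases open it by addition at C2) and two electron-rich arenes that oxidise easily. The classical difficulty is that closing ring C onto an unsymmetrical tetraoxygenated benzene gives both 5,6,7- and 5,7,8-oxygenated isomers, and that prenylating a 5,7-dihydroxy ring A gives C6/C8 mixtures. The strategy rests on two relations in ring A: C8 is the only ring carbon para to O5, and C6 and C8 are the two carbons ortho to O7. A ring A taken from threefold-symmetric phloroglucinol (1) can close to only one isoflavone. A para-selective oxidation of the C5 phenol then writes the C8 methoxy group, and once C8 is filled a [3,3] shift from O7 can only finish at C6.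

## Retrosynthetic reasoning

**C6–prenyl bond.** The last bond made is the one between C6 and the prenyl CH2 of 12. Cutting it and re-attaching the five-carbon unit, inverted, to O7 leads back through dienone 11 to the tertiary allyl ether 9. The cut is placed here because the forward reaction is intramolecular and can only reach carbons ortho to O7. In 9 one of these, C8, already carries the methoxy group, so the C6/C8 question does not arise. The forward step must be a clean thermal [3,3] shift without loss of the tertiary allyl group.

**One C8–O bond (redox adjustment).** In 9 the oxygen at C5 and the methoxy oxygen at C8 are para, so 9 is a hydroquinone monoether. It cannot be the end point of an oxidation, because it is easier to oxidise than anything it could be made from. It is therefore traced back to its doubly methoxylated, two-electron-oxidised form, the quinone monoketal 10. A mild reductant returns 9 from 10 with loss of one of the two C8 methoxy groups.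

**Both C8–O bonds (key disconnection).** Cutting the two C8–O bonds of 10 gives 8, which has hydrogen at C8. The cut is made at this carbon because no symmetric ring A precursor carries oxygen there, and because introducing it after ring C exists avoids the 6-/8-oxygenation ambiguity. The forward reaction has to take four electrons from ring A and not from ring B, and has to deliver both solvent alkoxy groups to C8 and not to C6.

**O7–C bond.** The tertiary allyl ether of 8 is traced to the alkyne 7 and then, by cutting the O7–C bond, to 5 and the propargyl chloride 6. O7 is chosen because the 7-hydroxyl of 5 is the most acidic one and can be alkylated without touching the chelated 5-hydroxyl. The alkyne is used because a tertiary propargylic electrophile is attacked at its tertiary carbon, whereas a prenyl-type electrophile would be attacked at the primary end.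

**O1–C2 and C2–C3 bonds.** Ring C of 5 is opened by removing C2, via enaminoketone 4, to the deoxybenzoin 3. The two hydroxyls ortho to the acyl group of 3 are equivalent, so the forward ring closure has no choice to make.

**Aryl–carbonyl bond.** Cutting the bond between the ketone carbon and the trihydroxyphenyl ring of 3 gives 1 and 2. The three nuclear positions of 1 are equivalent, so mono-acylation gives one product.

## Alternatives that were turned down

**Alternative 1: aldehyde C–H activation and alkyne annulation.**
- Disconnection: ring C is cut at C3–C4 and O1–C2 into the ring A salicylaldehyde A2 and the aryl silyl alkyne A3.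
- Forward key step: with [RhCl2(C5Me5)]2 and Cu(OAc)2 as oxidant, phenoxide-bound trivalent rhodium inserts into the aldehyde C–H bond. The acyl–rhodium adds across A3 so that the aryl-bearing carbon bonds to the acyl carbon, and C–O reductive elimination closes ring C to the 2-silylisoflavone A1. Protodesilylation and removal of two methoxymethyl groups would follow.
- For: it is convergent, the ring A pattern is fixed before ring C exists, the silyl group steers the insertion, and no electron-rich arene has to be oxidised selectively.
- Against: A2 is a hexasubstituted benzene with formyl, hydroxyl, methoxy, methoxymethoxy, prenyl and methoxymethoxy groups in sequence. Making it means solving the same positional problem on a benzene, in more steps than the whole chosen route. The crowded aldehyde can decarbonylate at the acyl–rhodium stage. The prenyl alkene is a competing ligand for cationic rhodium under hot oxidising conditions. Acidic removal of the methoxymethyl groups next to the prenyl group invites chroman closure.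
- Comparison: Alternative 1 is stronger on convergence and on freedom from redox selectivity. The chosen route offers seven linear steps from a symmetric commodity triol, with no protecting group to remove.

**Alternative 2: oxidative quinone relay.**
- Disconnection: the O1–C8a bond of the target skeleton is cut and ring C is re-attached at the other ortho carbon of the acyl group, which leads to the isomeric 6-hydroxyisoflavone A5.
- Forward key step: PhI(OAc)2 in aqueous acetonitrile oxidises the para-alkoxyphenol of A5, water adds at the old C8a, and the hemiketal collapses to the 2-acyl-1,4-benzoquinone A6 with release of the enol. The enol oxygen adds to the free quinone carbon next to the acyl group and closes the new ring C, giving the hydroquinone A4. Methylation of its unchelated 8-hydroxyl and removal of the methoxymethyl group would finish the synthesis.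
- For: one operation transposes ring C and creates both the C5 and C8 oxygens. The two new hydroxyls are differentiated by chelation. The trivalent iodine oxidant selects the phenol by ligand exchange, a mechanistic discrimination from ring B that is better than the purely potential-based one of an anode.
- Against: A5 needs its own multistep synthesis with a prenyl group placed at its C8. The free enol of A6 can add through carbon, lose its formyl carbon by hydrolysis, or be outrun by water adding to the quinone. A4 is a hydroquinone that the oxidant will take on to a quinone. Two further steps are needed, one an acidic deprotection beside a prenyl group.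
- Comparison: Alternative 2 is stronger on chemoselectivity of the oxidant. The chosen route offers a shorter sequence, a stable end point for the oxidation (a ketal that carries no phenol) and a 7-O substituent that is the prenyl source itself.

**Alternative 3: squarate cyclobutenone cascade.**
- Disconnection: ring A is cut at C4a–C5, leading to the racemic 4-methoxy-4-pyranonyl cyclobutenone A8 built from a squarate ester.
- Forward key step: heating A8 opens the four-membered ring conrotatorily to a dienylketene. The ketene carbon bonds to the adjacent pyranone CH in a six-electron electrocyclisation, and tautomerisation gives 7-O-isopropyl-6-prenylisocaviunin A7. Removal of the isopropyl group would finish the synthesis.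
- For: every ring A substituent is fixed by connectivity, the step is thermal and neutral, and the C5 hydroxyl is formed free and chelated.
- Against: A8 requires the addition of a 2-metallated 5-aryl-4-pyranone to a prenylated squarate. That nucleophile is not a standard reagent, since pyranones are themselves electrophiles, and the 5-arylpyranone has to be made first. O-Methylation of a hindered tertiary alkoxide follows. The final Lewis-acid cleavage of the 7-O-isopropyl ether must spare the neighbouring 8-methoxy group, the ring B ethers and the prenyl alkene. The sequence is several steps longer.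
- Comparison: Alternative 3 is stronger on regiochemical certainty. The chosen route offers brevity, cheap starting materials and no final deprotection, at the price of one unprecedented oxidation.

Key step: step 5

## Steps

Step 1
Reactants: 1 phloroglucinol; 2 2,4,5-trimethoxyphenylacetic acid
Product: 3 1-(2,4,6-trihydroxyphenyl)-2-(2,4,5-trimethoxyphenyl)ethan-1-one
Conditions: BF3·OEt2 (as solvent), 85 °C; then aq. NaOAc
Reagents that add atoms: none
Why: Friedel–Crafts acylation: BF3 activates the acid, and phloroglucinol, with three equivalent and strongly activated positions, is C-acylated once. The ketone formed is held as a deactivated boron chelate, which should prevent a second acylation.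

Step 2
Reactants: 3 1-(2,4,6-trihydroxyphenyl)-2-(2,4,5-trimethoxyphenyl)ethan-1-one
Product: 5 5,7-dihydroxy-2',4',5'-trimethoxyisoflavone, via enaminoketone 4 (not isolated)
Conditions: BF3·OEt2, MsCl, DMF, 50 to 90 °C
Reagents that add atoms: N,N-dimethylformamide, CN(C)C=O
Why: Vilsmeier-type formylation followed by addition–elimination: the iminium reagent formed from DMF and MsCl attacks the activated methylene carbon to give 4, an ortho hydroxyl adds to the aminomethylene carbon, and dimethylamine is lost to close the pyranone. The two ortho hydroxyls of 3 are equivalent, so only one isoflavone can form.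

Step 3
Reactants: 5 5,7-dihydroxy-2',4',5'-trimethoxyisoflavone; 6 3-chloro-3-methylbut-1-yne
Product: 7 5-hydroxy-7-(1,1-dimethylprop-2-ynyloxy)-2',4',5'-trimethoxyisoflavone
Conditions: K2CO3, KI (cat.), CuI (cat.), acetone, 60 °C
Reagents that add atoms: none
Why: Copper-catalysed propargylic O-alkylation (Williamson type): carbonate ionises only the 7-hydroxyl, which is vinylogous to the C4 carbonyl and the most acidic, while the 5-hydroxyl stays in its hydrogen bond. The copper acetylide of 6 ionises to an allenylidene-type electrophile that takes the phenoxide at the tertiary carbon.

Step 4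
Reactants: 7 5-hydroxy-7-(1,1-dimethylprop-2-ynyloxy)-2',4',5'-trimethoxyisoflavone
Product: 8 5-hydroxy-7-(1,1-dimethylallyloxy)-2',4',5'-trimethoxyisoflavone
Conditions: H2 (1 atm), Pd/CaCO3 poisoned with Pb(OAc)2 (Lindlar catalyst), quinoline, EtOAc, rt
Reagents that add atoms: none
Why: Lindlar semihydrogenation: the poisoned palladium surface adds one equivalent of hydrogen to the terminal alkyne and releases the alkene. The conjugated C2=C3 bond of the chromone and the aryl ether C–O bond should not react under these conditions.

Step 5
Reactants: 8 5-hydroxy-7-(1,1-dimethylallyloxy)-2',4',5'-trimethoxyisoflavone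
Product: 10 8,8-dimethoxy-7-(1,1-dimethylallyloxy)-3-(2,4,5-trimethoxyphenyl)-8H-chromene-4,5-dione, via C8-methoxy phenol 9 (not isolated)
Conditions: graphite anode, Pt cathode, undivided cell, LiClO4 (0.1 M), LiOMe (0.2 equiv), 2,6-lutidine (2 equiv), MeOH, 0 °C, anode held at the phenolate wave (set by cyclic voltammetry), 4 F/mol; then pH 7 buffer
Reagents that add atoms: methanol, CO
Why: Proposed new method: the chelated phenol, which 2,6-lutidine alone cannot ionise, is deprotonated by the sub-stoichiometric methoxide (regenerated at the cathode as fast as the anode releases protons), and the phenolate loses two electrons to a phenoxenium ion that methanol captures at C8, giving phenol 9 after proton loss. Phenol 9 is a hydroquinone monoether and oxidises at a lower potential than 8, so it cannot accumulate; a second two-electron oxidation gives an oxocarbenium ion at C8 that takes a second methanol and ends as the cross-conjugated monoketal 10, which has no phenol and should be inert at the working potential. The closest known reaction type is the anodic or PhI(OAc)2-mediated oxidation of para-unsubstituted phenols in methanol to 4,4-dimethoxycyclohexa-2,5-dienones, which has not been shown on a chelated 5-hydroxyisoflavone. No ring is closed and no stereocentre is created, since C8 of 10 carries two identical methoxy groups. Two selectivities are needed: C8 over C6, and ring A over the trimethoxyphenyl ring B. The first follows from the para preference of phenoxenium capture, which gives the cross-conjugated 2,5-dienone, whereas capture at C6 would give a linearly conjugated 2,4-dienone at a carbon squeezed between the C5 oxygen and the tertiary ether. The second rests on potential: the phenolate should oxidise well before ring B, which is why the anode is held at the phenolate wave instead of passing a fixed current, whose potential would climb to the ring B wave as 8 is used up. 2,6-Lutidine buffers the acid at the anode surface so that neither the ketal nor the tertiary allyl ether is ionised.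

Step 6
Reactants: 10 8,8-dimethoxy-7-(1,1-dimethylallyloxy)-3-(2,4,5-trimethoxyphenyl)-8H-chromene-4,5-dione
Product: 9 5-hydroxy-8-methoxy-7-(1,1-dimethylallyloxy)-2',4',5'-trimethoxyisoflavone (the compound passed through without isolation in step 5)
Conditions: Na2S2O4, NaHCO3, THF/H2O, 0 °C to rt
Reagents that add atoms: none
Why: Reductive aromatisation of a quinone monoketal to a 4-methoxyphenol: electron transfer to the dienone gives a radical anion that expels methoxide from C8, and the second electron and a proton give phenol 9. The buffered, non-acidic medium should leave the tertiary allyl ether intact, and dithionite does not reduce the chromone.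

Step 7
Reactants: 9 5-hydroxy-8-methoxy-7-(1,1-dimethylallyloxy)-2',4',5'-trimethoxyisoflavone
Product: 12 6-prenylisocaviunin (5,7-dihydroxy-8-methoxy-6-(3-methylbut-2-enyl)-2',4',5'-trimethoxyisoflavone), via cyclohexadienone 11 (not isolated)
Conditions: PhNEt2, 140 °C, degassed
Reagents that add atoms: none
Why: Aromatic Claisen rearrangement: the 1,1-dimethylallyl ether shifts through a six-membered transition state with allylic inversion, so the group arrives on carbon as a prenyl unit, and dienone 11 enolises to the phenol. C8 carries the methoxy group, so only migration to C6 can re-aromatise. The basic solvent suppresses acid-induced ether cleavage and chroman formation.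

## Compound list

1 | phloroglucinol | Oc1cc(O)cc(O)c1 | starting material
2 | 2,4,5-trimethoxyphenylacetic acid | COc1cc(OC)c(CC(=O)O)cc1OC | starting material
3 | 1-(2,4,6-trihydroxyphenyl)-2-(2,4,5-trimethoxyphenyl)ethan-1-one | COc1cc(OC)c(CC(=O)c2c(O)cc(O)cc2O)cc1OC | intermediate
4 | 3-(dimethylamino)-2-(2,4,5-trimethoxyphenyl)-1-(2,4,6-trihydroxyphenyl)prop-2-en-1-one (push–pull alkene, geometry not fixed) | CN(C)C=C(c1cc(OC)c(OC)cc1OC)C(=O)c1c(O)cc(O)cc1O | intermediate
5 | 5,7-dihydroxy-2',4',5'-trimethoxyisoflavone (5,7-dihydroxy-3-(2,4,5-trimethoxyphenyl)-4H-chromen-4-one) | COc1cc(OC)c(-c2coc3cc(O)cc(O)c3c2=O)cc1OC | intermediate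
6 | 3-chloro-3-methylbut-1-yne | CC(C)(Cl)C#C | starting material
7 | 5-hydroxy-7-(1,1-dimethylprop-2-ynyloxy)-2',4',5'-trimethoxyisoflavone | COc1cc(OC)c(-c2coc3cc(OC(C)(C)C#C)cc(O)c3c2=O)cc1OC | intermediate
8 | 5-hydroxy-7-(1,1-dimethylallyloxy)-2',4',5'-trimethoxyisoflavone | COc1cc(OC)c(-c2coc3cc(OC(C)(C)C=C)cc(O)c3c2=O)cc1OC | intermediate
9 | 5-hydroxy-8-methoxy-7-(1,1-dimethylallyloxy)-2',4',5'-trimethoxyisoflavone | COc1cc(OC)c(-c2coc3c(OC)c(OC(C)(C)C=C)cc(O)c3c2=O)cc1OC | intermediate
10 | 8,8-dimethoxy-7-(1,1-dimethylallyloxy)-3-(2,4,5-trimethoxyphenyl)-8H-chromene-4,5-dione | COc1cc(OC)c(-c2coc3c(c2=O)C(=O)C=C(OC(C)(C)C=C)C3(OC)OC)cc1OC | intermediate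
11 | 5-hydroxy-8-methoxy-6-(3-methylbut-2-enyl)-3-(2,4,5-trimethoxyphenyl)-6H-chromene-4,7-dione (racemic at C6) | COc1cc(OC)c(cc1OC)C2=COC3=C(OC)C(=O)C(CC=C(C)C)C(O)=C3C2=O | intermediate
12 | 6-prenylisocaviunin (5,7-dihydroxy-8-methoxy-6-(3-methylbut-2-enyl)-3-(2,4,5-trimethoxyphenyl)-4H-chromen-4-one) | COc1cc(OC)c(-c2coc3c(OC)c(O)c(CC=C(C)C)c(O)c3c2=O)cc1OC | target

## Step count and least certain steps

Total step count: 7. Longest linear sequence: 7 (the route is linear from 1 and 2).

**Step 5 (key step, proposed new method).** Three processes can defeat it.
- Electron loss from ring B can compete with that from the ring A phenolate if the two waves are not resolved, which would lead to methoxylation or coupling on ring B.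
- After the first electron the phenoxyl radical has no para donor, so its further oxidation is slow and radical–radical coupling can outrun solvent capture.
- Methoxide can add at C2 of the product and open the pyranone.

Fallback with known chemistry, setting out from 5 and returning at 9:
- 5 is benzylated at the 7-hydroxyl (BnBr, K2CO3, acetone) to 7-benzyloxy-5-hydroxy-2',4',5'-trimethoxyisoflavone F1.
- Elbs persulfate oxidation (K2S2O8, aqueous KOH/pyridine, 0 to 20 °C), the established para-hydroxylation of 5-hydroxyflavonoids, gives the potassium C8 sulfate F2.
- Warm dilute HCl hydrolyses F2 to 7-benzyloxy-5,8-dihydroxy-2',4',5'-trimethoxyisoflavone F3.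
- Me2SO4 and K2CO3 in acetone methylate only the unchelated 8-hydroxyl, giving 7-benzyloxy-5-hydroxy-8-methoxy-2',4',5'-trimethoxyisoflavone F4.
- Hydrogenolysis (H2, Pd/C, EtOAc) gives isocaviunin F5.
- Propargylation as in step 3 gives 5-hydroxy-8-methoxy-7-(1,1-dimethylprop-2-ynyloxy)-2',4',5'-trimethoxyisoflavone F6, and semihydrogenation as in step 4 gives 9.

**Step 6.** Sulfur nucleophiles (sulfoxylate, hydrogen sulfite) may add to the electron-poor enedione or displace the tertiary allyloxy group at C7 by addition–elimination, in place of the wanted electron transfer. The classical acidic zinc reduction cannot be used on 10 because acid would ionise the tertiary allyl vinylogous ester.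

Fallback, setting out from 10 and returning at 12: 10 is warmed in toluene (80 to 110 °C) so that the allyl vinyl ether unit C6=C7–O–CMe2–CH=CH2 undergoes the aliphatic Claisen rearrangement known for allyl enol ethers of cyclic 1,3-diones. This gives 7-hydroxy-8,8-dimethoxy-6-prenyl-3-(2,4,5-trimethoxyphenyl)-8H-chromene-4,5-dione F7, which has no tertiary ether and no addition–elimination site. Zn dust in AcOH/THF at rt then reduces F7 with loss of methanol directly to 12. This detour also bypasses step 7.

**Step 7.** At the temperature of the shift the tertiary ether can fragment with loss of the five-carbon unit, and after the shift a neighbouring hydroxyl can add to the prenyl alkene and close a chroman ring.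

Fallback, setting out from 9 and returning at 12: 9 is heated in Ac2O with NaOAc (140 °C), so that the 5-hydroxyl is acetylated and the 7-hydroxyl is trapped as its acetate as soon as the rearrangement frees it. This gives 5,7-di-O-acetyl-6-prenylisocaviunin F8, in which no hydroxyl can cyclise. K2CO3 in MeOH at rt then removes both acetates to give 12.

**Step 3.** The tertiary propargyl chloride may eliminate to the enyne faster than it is substituted, and substitution may be slow at the hindered carbon, leaving unreacted 5.

Fallback, setting out from 5 and returning at 8: Tsuji–Trost O-allylation with tert-butyl 2-methylbut-3-en-2-yl carbonate and Pd(PPh3)4 (zerovalent palladium) in THF at 0 °C. Under kinetic control the phenoxide attacks the more substituted end of the 1,1-dimethylallyl palladium intermediate and gives 8 directly, which also removes step 4. No new compound is formed on the way.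

## Further compounds

F1 | step 5 | 7-(benzyloxy)-5-hydroxy-3-(2,4,5-trimethoxyphenyl)-4H-chromen-4-one | COc1cc(OC)c(-c2coc3cc(OCc4ccccc4)cc(O)c3c2=O)cc1OC
F2 | step 5 | potassium 7-(benzyloxy)-5-hydroxy-4-oxo-3-(2,4,5-trimethoxyphenyl)-4H-chromen-8-yl sulfate | COc1cc(OC)c(-c2coc3c(OS(=O)(=O)[O-])c(OCc4ccccc4)cc(O)c3c2=O)cc1OC.[K+]
F3 | step 5 | 7-(benzyloxy)-5,8-dihydroxy-3-(2,4,5-trimethoxyphenyl)-4H-chromen-4-one | COc1cc(OC)c(-c2coc3c(O)c(OCc4ccccc4)cc(O)c3c2=O)cc1OC
F4 | step 5 | 7-(benzyloxy)-5-hydroxy-8-methoxy-3-(2,4,5-trimethoxyphenyl)-4H-chromen-4-one | COc1cc(OC)c(-c2coc3c(OC)c(OCc4ccccc4)cc(O)c3c2=O)cc1OC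
F5 | step 5 | isocaviunin (5,7-dihydroxy-8-methoxy-3-(2,4,5-trimethoxyphenyl)-4H-chromen-4-one) | COc1cc(OC)c(-c2coc3c(OC)c(O)cc(O)c3c2=O)cc1OC
F6 | step 5 | 5-hydroxy-8-methoxy-7-[(2-methylbut-3-yn-2-yl)oxy]-3-(2,4,5-trimethoxyphenyl)-4H-chromen-4-one | COc1cc(OC)c(-c2coc3c(OC)c(OC(C)(C)C#C)cc(O)c3c2=O)cc1OC
F7 | step 6 | 7-hydroxy-8,8-dimethoxy-6-(3-methylbut-2-en-1-yl)-3-(2,4,5-trimethoxyphenyl)-4H-chromene-4,5(8H)-dione | COc1cc(OC)c(-c2coc3c(c2=O)C(=O)C(CC=C(C)C)=C(O)C3(OC)OC)cc1OC
F8 | step 7 | 8-methoxy-6-(3-methylbut-2-en-1-yl)-4-oxo-3-(2,4,5-trimethoxyphenyl)-4H-chromene-5,7-diyl diacetate | COc1cc(OC)c(-c2coc3c(OC)c(OC(C)=O)c(CC=C(C)C)c(OC(C)=O)c3c2=O)cc1OC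
F0 | step 3 | none | none
A1 | alternative 1 | 5,7-bis(O-methoxymethyl)-2-trimethylsilyl-6-prenylisocaviunin | COCOc1c(CC=C(C)C)c(OCOC)c(OC)c2oc([Si](C)(C)C)c(-c3cc(OC)c(OC)cc3OC)c(=O)c12
A2 | alternative 1 | 2-hydroxy-3-methoxy-4,6-bis(methoxymethoxy)-5-(3-methylbut-2-en-1-yl)benzaldehyde | O=Cc1c(O)c(OC)c(OCOC)c(CC=C(C)C)c1OCOC
A3 | alternative 1 | trimethyl[(2,4,5-trimethoxyphenyl)ethynyl]silane | COc1cc(OC)c(C#C[Si](C)(C)C)cc1OC
A4 | alternative 2 | 5,8-dihydroxy-7-(methoxymethoxy)-6-prenyl-2',4',5'-trimethoxyisoflavone | COCOc1c(O)c2occ(-c3cc(OC)c(OC)cc3OC)c(=O)c2c(O)c1CC=C(C)C
A5 | alternative 2 | 6-hydroxy-7-(methoxymethoxy)-8-prenyl-2',4',5'-trimethoxyisoflavone | COCOc1c(O)cc2c(=O)c(-c3cc(OC)c(OC)cc3OC)coc2c1CC=C(C)C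
A6 | alternative 2 | 2-[3-hydroxy-2-(2,4,5-trimethoxyphenyl)prop-2-enoyl]-5-(methoxymethoxy)-6-(3-methylbut-2-en-1-yl)cyclohexa-2,5-diene-1,4-dione (enol geometry not fixed) | O=C1C(CC=C(C)C)=C(OCOC)C(=O)C=C1C(=O)C(=CO)c1cc(OC)c(OC)cc1OC
A7 | alternative 3 | 7-O-isopropyl-6-prenylisocaviunin | COc1cc(OC)c(-c2coc3c(OC)c(OC(C)C)c(CC=C(C)C)c(O)c3c2=O)cc1OC
A8 | alternative 3 | 4-methoxy-2-(3-methylbut-2-en-1-yl)-4-[4-oxo-5-(2,4,5-trimethoxyphenyl)-4H-pyran-2-yl]-3-(propan-2-yloxy)cyclobut-2-en-1-one (racemic) | O=C1C(CC=C(C)C)=C(OC(C)C)C1(OC)c1cc(=O)c(-c2cc(OC)c(OC)cc2OC)co1
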